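**Assumptions (one line each):** The target has no stereocentres (the prenyl alkene has two identical Me groups, so no E/Z), so "single enantiomer" is moot. 2′,6′-Dihydroxy-4′-methoxyacetophenone is taken as commercially available.

## Retrosynthesis
1. Target ⇒ 2′,4′-bis-MOM isoflavone. The 6-prenyl group is installed regiospecifically by an aromatic Claisen [3,3] rearrangement of a 5-O-(1,1-dimethylallyl) ether. C6 is the only free ortho position of 5-O, and the reverse-prenyl ether gives the normal prenyl chain.
2. The tertiary ether comes from the chelated peri-OH of the isoflavone by a proposed new Pd-catalysed Markovnikov O-prenylation (the key new step).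
3. Isoflavone ⇐ Suzuki coupling of 3-iodo-5-hydroxy-7-methoxychromone with 2,4-bis(MOM-oxy)phenylboronic acid.
4. The chromone (C) ring is built first, from the symmetric 2,6-dihydroxy-4-methoxyacetophenone (A ring) by enaminone formation and iodocyclisation, so there is no ring-closure regiochemistry issue. Ring order: A ring, then C ring, then B ring attached, then the prenyl group at C6.

## Route

**Step 1**
Reactants: 1 (2′,6′-dihydroxy-4′-methoxyacetophenone); 2 (DMF-DMA)
Product: 3, (E)-3-(dimethylamino)-1-(2,6-dihydroxy-4-methoxyphenyl)prop-2-en-1-one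
Conditions: 2 (3 equiv), toluene, 100 °C, 4 h
Reagents that add atoms: DMF-DMA, CN(C)C(OC)OC (=2, supplies the =CH–NMe2 unit)
Why: Methyl-ketone condensation with an amide acetal gives the enaminone. The two phenols are equivalent by symmetry, so only one product is possible.

**Step 2**
Reactants: 3
Product: 4, 3-iodo-5-hydroxy-7-methoxy-4H-chromen-4-one
Conditions: I2 (1.2 equiv), CHCl3, 0 °C to rt, 2 h; Na2S2O3 workup
Reagents that add atoms: I2, II
Why: Iodination of the enaminone α-carbon followed by phenol attack and loss of HNMe2 closes the pyranone ring (iodine-mediated enaminone cyclisation). The second OH stays as the chelated 5-OH.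

**Step 3**
Reactants: 5 (4-bromoresorcinol)
Product: 6, 1-bromo-2,4-bis(methoxymethoxy)benzene
Conditions: MOMCl (2.5 equiv), iPr2NEt, CH2Cl2, 0 °C to rt
Reagents that add atoms: MOMCl, ClCOC
Why: Standard acetal protection of both phenols.

**Step 4**
Reactants: 6
Product: 7, 2,4-bis(methoxymethoxy)phenylboronic acid
Conditions: n-BuLi, THF, −78 °C; then B(OMe)3; then aq. NH4Cl/HCl
Reagents that add atoms: B(OMe)3, COB(OC)OC
Why: MOM-assisted Br/Li exchange followed by borate trapping (borylation via lithium–halogen exchange).

**Step 5**
Reactants: 4; 7 (1.5 equiv)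
Product: 8, 3-[2,4-bis(methoxymethoxy)phenyl]-5-hydroxy-7-methoxychromone
Conditions: Pd(PPh3)4 (5 mol%), Na2CO3, DME/H2O 3:1, 80 °C, 6 h
Reagents that add atoms: none
Why: Suzuki–Miyaura coupling of the vinyl iodide forms the C3–C1′ bond. The chelated 5-OH and the MOM groups are inert.

**Step 6**
Reactants: 9 (prenol, 3-methylbut-2-en-1-ol)
Product: 10, prenyl methyl carbonate
Conditions: ClCO2Me, pyridine, CH2Cl2, 0 °C
Reagents that add atoms: methyl chloroformate, COC(Cl)=O
Why: Standard carbonate formation gives an allylic electrophile that ionises irreversibly (loss of CO2) with Pd(0).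

**Step 7**
Reactants: 8; 10 (2 equiv)
Product: 11, 5-O-(2-methylbut-3-en-2-yl) ether of 8
Conditions: Pd2(dba)3 (2.5 mol%), P(OPh)3 (20 mol%), THF, 40 °C, 12 h, no added base
Reagents that add atoms: prenyl methyl carbonate, COC(=O)OCC=C(C)C (=10, supplies the C5H9 unit)
Why: Proposed new method: Pd(0) ionises 10 to a π-prenyl-Pd cation and MeO⁻ (from CO2 loss), which deprotonates the H-bonded 5-OH. Kinetic control and a π-acidic phosphite ligand should give the tertiary (branched, Markovnikov) aryl ether. The ligand pulls positive charge onto the CMe2 terminus, and the hard, bulky, chelated phenoxide attacks there. Aryl ethers ionise far more slowly than the carbonate, so the tertiary ether is not re-funnelled to the linear ether. The closest known chemistry is Pd-catalysed reverse prenylation of indoles and Ir-catalysed branched allylic etherification, here applied to O-nucleophiles and tertiary selectivity on a peri-hydroxy ketone. No stereocentre is formed.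

**Step 8**
Reactants: 11
Product: 12, 6-prenyl-5-hydroxy-7-methoxy-3-[2,4-bis(MOM-oxy)phenyl]chromone
Conditions: PhNEt2, 130 °C, sealed tube, 16 h (wash with dilute HCl)
Reagents that add atoms: none
Why: Aromatic Claisen [3,3] of the 1,1-dimethylallyl aryl ether goes to C6, the only free ortho carbon (C4a is blocked), and inverts the allyl unit to give the normal prenyl chain. The amine base suppresses acid-mediated ionisation and chroman formation.

**Step 9**
Reactants: 12
Product: 13, 7-O-methylluteone
Conditions: 3 M HCl, MeOH/THF 3:1, 50 °C, 5 h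
Reagents that add atoms: none
Why: Acidolysis of the two aryl MOM acetals releases the 2′,4′-diol. The chelated 5-OH, the 7-OMe, the prenyl alkene and the chromone survive these mild conditions.

## Compound list
1 | 2′,6′-dihydroxy-4′-methoxyacetophenone | CC(=O)c1c(O)cc(OC)cc1O | starting material
2 | N,N-dimethylformamide dimethyl acetal | CN(C)C(OC)OC | starting material
3 | (E)-enaminone | CN(C)/C=C/C(=O)c1c(O)cc(OC)cc1O | intermediate
4 | 3-iodo-5-hydroxy-7-methoxychromone | COc1cc(O)c2c(c1)occ(I)c2=O | intermediate
5 | 4-bromoresorcinol | Oc1ccc(Br)c(O)c1 | starting material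
6 | 1-bromo-2,4-bis(MOM-oxy)benzene | COCOc1ccc(Br)c(OCOC)c1 | intermediate
7 | 2,4-bis(MOM-oxy)phenylboronic acid | COCOc1ccc(B(O)O)c(OCOC)c1 | intermediate
8 | 5-hydroxy-7-methoxy-3-[2,4-bis(MOM-oxy)phenyl]chromone | COc1cc(O)c2c(c1)occ(-c1ccc(OCOC)cc1OCOC)c2=O | intermediate
9 | prenol | CC(C)=CCO | starting material
10 | prenyl methyl carbonate | COC(=O)OCC=C(C)C | intermediate
11 | 5-O-(2-methylbut-3-en-2-yl) ether of 8 | C=CC(C)(C)Oc1cc(OC)cc2occ(-c3ccc(OCOC)cc3OCOC)c(=O)c12 | intermediate
12 | 6-prenyl-5-hydroxy isoflavone, bis-MOM | COc1cc2occ(-c3ccc(OCOC)cc3OCOC)c(=O)c2c(O)c1CC=C(C)C | intermediate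
13 | 7-O-methylluteone (achiral) | COc1cc2occ(-c3ccc(O)cc3O)c(=O)c2c(O)c1CC=C(C)C | target

## Step count
Total steps: 9. Longest linear sequence: 6 steps (1→3→4→8→11→12→13, which is Steps 1, 2, 5, 7, 8, 9; the boronic acid branch, Steps 3, 4, 5, 7, 8, 9, is also 6).

## Three steps most likely to fail
1. **Step 7 (proposed new Pd-catalysed tertiary O-prenylation).** Linear O-prenyl ether or C-prenylation at C6/C8 may dominate instead of the tertiary ether.
   - Fallback: known Cu(II)/DBU etherification of the chelated 5-OH with 3-chloro-3-methylbut-1-yne (as its Cs phenoxide, CuI-catalysed if needed), then Lindlar semihydrogenation of the alkyne to give 11 by known chemistry.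
2. **Step 8 (Claisen of the tertiary ether).** Ionisation may compete with [3,3], giving chromans or 8-prenyl products.
   - Fallback: avoid the tertiary ether by 5-O-allylation of 8 (allyl bromide, K2CO3), thermal allyl Claisen to the 6-allyl-5-OH compound, then cross-metathesis with 2-methyl-2-butene (Hoveyda–Grubbs II) to give 12.
3. **Step 9 (MOM removal).** Acid may cyclise 5-OH onto the prenyl group or partly isomerise the alkene.
   - Fallback: use 2,4-bis(benzyloxy)phenylboronic acid in Step 5, carry it through Steps 7 and 8, and remove the benzyl ethers with BCl3 and pentamethylbenzene at −78 °C.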